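## Analysis of the target

Target 13 is a sesquiterpene coumarin ether. It is a 5-hydroxycoumarin (benzene ring A, C4a–C8a; pyranone ring B, O1–C4) whose O7 carries C1' of an open farnesyl-type chain C1'–C11', with methyl groups on C3', C7' and C11'. The chain holds two E-trisubstituted alkenes, C2'=C3' and C6'=C7', and ends in the contiguous triol C9'(OH)–C10'(OH)–C11'(CH3)2OH. Only C9' and C10' are stereogenic: both are R, they are neighbours, and in the zigzag drawing their hydroxyl groups lie anti (erythro), while C11' bears two equal methyl groups. This anti pattern cannot come from syn dihydroxylation of an E alkene. It is the imprint of anti opening of a trans-9',10'-epoxide, so the triol is the hydrate of a trans-2,3-epoxy alcohol whose carbinol carbon is C11', and the plan exploits this feature. Any oxidation must pick its alkene among the coumarin C3=C4 bond and the electron-rich chain alkenes, at a chain end remote from every other handle. The sensitive groups are: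
- the allyl aryl ether O7–C1' (acid, heat, zerovalent palladium);
- the lactone of ring B (hydride, hard nucleophiles, strong base);
- the O5–H phenol, which binds oxophilic metals and competes with O7–H on alkylation.

The difficulty is selectivity rather than size. Two adjacent stereocentres must be set at the far end of a polyene with no ring or resident stereocentre to lean on. The E geometry of C6'=C7', one methylene (C8') away, must also survive.

## Retrosynthetic reasoning

**13 ⇒ 12.** The acyl–oxygen bonds at O5 and O9' are cut. Both esters fall in one mild transesterification, so the last step touches no stereocentre, no alkene and not the allyl aryl ether.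

**12 ⇒ 11.** The C9'–O(acyl) bond is cut back to the trans-epoxide 11, which is (9'S,10'R). Attack of an oxygen nucleophile at C9' with inversion gives 9'R and leaves 10'R untouched. Attack at C10' would lead to the mirror-image triol, so regioselectivity here equals enantiopurity. The cut is placed at C9' because C10' is neopentyl-like (next to quaternary C11') and inductively deactivated. A chelate between O11' and the epoxide oxygen also steers a carboxylic acid to the distal carbon.

**11 ⇒ 10 (key disconnection).** Both C–O bonds of the oxirane are cut, which leads to the achiral tertiary allylic alcohol 10. Three things are gained: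
- C9' and C10' are set together, their relative configuration by the E alkene and their absolute configuration by one catalyst.
- The C11'–OH that the target needs anyway becomes the handle that selects C9'=C10' out of four C=C bonds.
- No protecting group is needed in the chain.

The sequence allylic alcohol, epoxy alcohol, triol also copies the way in which oxidised prenyl termini are presumed to arise in nature.

**10 ⇒ 7 + 9.** The C8'–C9' bond is cut. This is the seam between a C10 geranyl unit, which brings both E-trisubstituted alkenes from the terpene pool, and a C5 unit. C8' is taken as the allyl electrophile and C9' as the vinyl nucleophile, because this polarity joins at the primary terminus. The reverse polarity, a C8' allyl-metal adding to a C9' carbonyl group, would react through C6' and give a branched chain.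

**9 ⇒ 8.** The C9'–Sn bond is cut. A syn hydrometalation of the terminal alkyne 8 has to place tin on the terminal carbon and fix the E geometry.

**7 ⇒ 6 ⇒ 4.** C8'–Br goes back to C8'–OH and then to C8'–H. The forward reaction oxidises only the E-methyl group of the terminal alkene of 4, with the over-oxidised enal 5 returned to 6 in the same operation.

**4 ⇒ 1 + 2.** The O7–C1' and O5–acyl bonds are cut. Etherification comes first, so the coumarin serves as the protecting group of the C1' oxygen throughout. The mono-ether 3 is capped at O5 in the same flask.

## Alternatives that were turned down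

**Alternative 1:** (textbook) Disconnection: O7–C1' as the last skeleton bond. Forward key step: Williamson or Mitsunobu etherification of 1 with the fully oxidised chain, carried as the cis-acetonide alcohol A1.
- The etherification builds no stereocentre and none of the hard C–O bonds, so the whole problem is merely moved into A1.
- A1 needs the same oxidation chemistry plus a temporary group on C1'–OH and an acetonide put on and taken off.
- The closing acidic acetonide removal would meet the acid-labile allyl aryl ether.
- A cis-dioxolane next to a free tertiary alcohol tends to migrate.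
- The count rises by about four steps with no gain in control.

**Alternative 2:** Disconnection: the C10'–O and C11'–O bonds on the C10'=C11' alkene of the 9'-carbinol A2. Forward key step: kinetic-resolution Sharpless epoxidation of racemic A2 to the erythro epoxy alcohol A3 with hydrolysis at C11', or OsO4-catalysed dihydroxylation of resolved A2.
- The Z-methyl group on C11' enforces, through A(1,3) strain, the rotamer with C9'–H eclipsing the alkene. In it a hydroxyl-directed oxidant gives the threo (syn) epoxy alcohol.
- This bias opposes the erythro preference of Ti(OiPr)4/dialkyl tartrate, so the resolution should be slow and unselective. It gives half of the material at best.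
- OsO4 would attack anti to the C9' oxygen and give the right anti relation, but C10'=C11' is deactivated by the allylic hydroxyl group, and C6'=C7' would react first.
- A2 itself needs the unfavourable allyl-metal polarity at C8', and such reagents do not tolerate ring B.

**Alternative 3:** Disconnection: C5'–C6' in the middle of the 1,5-diene. Forward key step: cathodic decarboxylative alkenylation, catalysed by NiCl2·glyme/2,2'-bipyridine, of the N-hydroxyphthalimide ester of acid A5 with the vinyl iodide A4. Both stereocentres of A4 come from the chiral-pool lactone A6, whose configuration maps correctly onto C9' and C10'.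
- The cut removes and rebuilds an E alkene that 2 supplies for free.
- A5 must be made by oxidative cleavage of the very geranyl ether used here.
- A4 needs about six steps: double methyl addition, activation of C8', acetylide displacement, carboalumination–iodination with Me3Al/Cp2ZrCl2, and protecting-group shuffling.
- The electron-poor C3=C4 bond of the coumarin is itself reducible at the cathode.
- The acetonide again has to leave under acid.
- The route would exceed twelve steps.

Key step: step 6

Assumption: 1, 2 and 8 are bought. The ligand enantiomer is chosen to deliver oxygen to the face of C9'=C10' that gives (9'S,10'R)-11; both enantiomers of the ligand are equally available.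

## Route

**Step 1**
Reactants: 1 5,7-dihydroxycoumarin; 2 geranyl bromide [(2E)-1-bromo-3,7-dimethylocta-2,6-diene]
Product: 4 7-(geranyloxy)-2-oxo-2H-chromen-5-yl pivalate, via 7-geranyloxy-5-hydroxycoumarin 3 (not isolated)
Conditions: K2CO3 (1.05 equiv), 2 (1.0 equiv), acetone, rt; then K2CO3 (2 equiv), PivCl (1.3 equiv), DMAP (5 mol %), 0 °C to rt
Reagents that add atoms: pivaloyl chloride CC(C)(C)C(=O)Cl
Why: Williamson ether synthesis followed by O-acylation in the same flask. With one equivalent of base the more acidic and less hindered O7–H (O5–H is peri to C4–H) should be ionised and alkylated by SN2 at C1' with the E alkene retained. The remaining O5–H is capped so that no free phenol meets the later metal catalysts.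

**Step 2**
Reactants: 4 7-(geranyloxy)-2-oxo-2H-chromen-5-yl pivalate
Product: 6 7-{[(2E,6E)-8-hydroxy-3,7-dimethylocta-2,6-dien-1-yl]oxy}-2-oxo-2H-chromen-5-yl pivalate, via 8'-enal 5 (not isolated)
Conditions: SeO2 (0.3 equiv), tBuOOH (3 equiv), salicylic acid (10 mol %), CH2Cl2, 0 °C to rt; then NaBH4, CeCl3·7H2O, MeOH/THF, −40 °C
Reagents that add atoms: tert-butyl hydroperoxide CC(C)(C)OO (terminal oxidant); selenium dioxide O=[Se]=O (oxygen carrier)
Why: Riley oxidation by an ene reaction and [2,3]-shift, which targets the E-methyl group (C8') of the more electron-rich C6'=C7' alkene, while C2'=C3' is deactivated by the allylic aryloxy group. The part that runs on to enal 5 is returned to 6 by a Luche 1,2-reduction, cold enough to spare the lactone and the pivalate.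

**Step 3**
Reactants: 6 7-{[(2E,6E)-8-hydroxy-3,7-dimethylocta-2,6-dien-1-yl]oxy}-2-oxo-2H-chromen-5-yl pivalate
Product: 7 7-{[(2E,6E)-8-bromo-3,7-dimethylocta-2,6-dien-1-yl]oxy}-2-oxo-2H-chromen-5-yl pivalate
Conditions: CBr4, PPh3, CH2Cl2, −20 to 0 °C
Reagents that add atoms: carbon tetrabromide BrC(Br)(Br)Br
Why: Appel reaction. The primary allylic alcohol is displaced by SN2 under neutral conditions, so neither alkene geometry nor the ester, lactone or aryl ether is disturbed.

**Step 4**
Reactants: 8 2-methylbut-3-yn-2-ol
Product: 9 (E)-2-methyl-4-(tributylstannyl)but-3-en-2-ol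
Conditions: Bu3SnH (1.1 equiv), PdCl2(PPh3)2 (1 mol %), THF, 0 °C to rt
Reagents that add atoms: tributyltin hydride CCCC[SnH](CCCC)CCCC
Why: Palladium-catalysed syn hydrostannation of a terminal alkyne. The bulky tertiary carbinol should send tin to the terminal carbon, and syn addition then fixes the E geometry.

**Step 5**
Reactants: 7 7-{[(2E,6E)-8-bromo-3,7-dimethylocta-2,6-dien-1-yl]oxy}-2-oxo-2H-chromen-5-yl pivalate; 9 (E)-2-methyl-4-(tributylstannyl)but-3-en-2-ol
Product: 10 7-{[(2E,6E,9E)-11-hydroxy-3,7,11-trimethyldodeca-2,6,9-trien-1-yl]oxy}-2-oxo-2H-chromen-5-yl pivalate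
Conditions: Pd2(dba)3 (2.5 mol %), AsPh3 (10 mol %), THF, rt to 40 °C
Reagents that add atoms: none
Why: Stille coupling of an allyl bromide with a vinylstannane under neutral conditions. Oxidative addition of zerovalent palladium to the C8'–Br bond is far faster than ionisation of the aryl ether at C1'. Reductive elimination at the less substituted terminus C8' should give the linear skipped diene with both alkene geometries retained.

**Step 6**
Reactants: 10 7-{[(2E,6E,9E)-11-hydroxy-3,7,11-trimethyldodeca-2,6,9-trien-1-yl]oxy}-2-oxo-2H-chromen-5-yl pivalate
Product: 11 7-{[(2E,6E)-8-[(2S,3R)-3-(2-hydroxypropan-2-yl)oxiran-2-yl]-3,7-dimethylocta-2,6-dien-1-yl]oxy}-2-oxo-2H-chromen-5-yl pivalate [the (9'S,10'R)-trans-epoxide]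
Conditions: Hf(OtBu)4 (10 mol %), C2-symmetric bis(hydroxamic acid) ligand from trans-cyclohexane-1,2-diamine (12 mol %; the enantiomer that gives 11), cumene hydroperoxide (1.5 equiv), 4 Å MS, toluene, 0 °C
Reagents that add atoms: cumene hydroperoxide CC(C)(OO)c1ccccc1
Why: Hydroxyl-directed catalytic asymmetric epoxidation of a tertiary allylic alcohol. The C11'–OH of 10 exchanges with a tert-butoxide on tetravalent hafnium held by the bis(hydroxamate), the hydroperoxide binds to the same metal, and its distal oxygen is passed to C9'=C10' inside this complex. The oxirane ring (O, C9', C10') closes by concerted suprafacial transfer of one oxygen atom to both carbons, so the E geometry of 10 is copied into the trans relation of 11. C9' (S) and C10' (R) are thus set together, their relative configuration by the alkene geometry and their absolute configuration by the ligand, which exposes one face of the bound alkene. The closest known reaction type is the epoxidation of tertiary allylic and homoallylic alcohols with this same metal–ligand pair, which answers the poor turnover of Ti(OiPr)4/dialkyl tartrate with fully substituted carbinols. The step needs chemoselectivity for one of four C=C bonds: only C9'=C10' can reach the metal-bound peroxide, since C6'=C7' is held away by the rigid E alkene, C2'=C3' is remote, and C3=C4 is electron-poor. The pivalate keeps O5 from competing for the metal. The precursor is achiral and carries no protecting group in the chain, so this step creates all the stereochemical information of 13.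

**Step 7**
Reactants: 11 the (9'S,10'R)-trans-epoxide
Product: 12 7-{[(2E,6E,9R,10R)-9-(benzoyloxy)-10,11-dihydroxy-3,7,11-trimethyldodeca-2,6-dien-1-yl]oxy}-2-oxo-2H-chromen-5-yl pivalate
Conditions: Ti(OiPr)4 (1.5 equiv), PhCO2H (2 equiv), CH2Cl2, rt
Reagents that add atoms: benzoic acid OC(=O)c1ccccc1
Why: Ti(OiPr)4-mediated regioselective opening of a 2,3-epoxy alcohol by a carboxylic acid. Tetravalent titanium chelates O11' and the epoxide oxygen, and benzoate attacks the distal, unhindered C9' by SN2 with inversion (S to R), while the neopentyl-like C10' keeps its C–O bond and its R configuration. The conditions are mild enough for the allyl aryl ether.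

**Step 8**
Reactants: 12 the (9'R,10'R)-9'-benzoate 5-pivalate
Product: 13 5-hydroxy-7-{[(2E,6E,9R,10R)-9,10,11-trihydroxy-3,7,11-trimethyldodeca-2,6-dien-1-yl]oxy}-2H-chromen-2-one (target)
Conditions: K2CO3 (2 equiv), MeOH, 0 °C to rt; aq NH4Cl work-up
Reagents that add atoms: none
Why: Base-mediated transesterification removes the benzoate and the aryl pivalate together by acyl–oxygen cleavage, so no stereocentre is touched. Any transient opening of the lactone is reversed on neutralisation, because the Z-configured hydroxycinnamate recloses.

## Compound list

1 | 5,7-dihydroxycoumarin | O=c1ccc2c(O)cc(O)cc2o1 | starting material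
2 | geranyl bromide | C/C(=C\CBr)CCC=C(C)C | starting material
3 | 7-geranyloxy-5-hydroxycoumarin | C/C(=C\COc1cc(O)c2ccc(=O)oc2c1)CCC=C(C)C | intermediate
4 | 7-(geranyloxy)-2-oxo-2H-chromen-5-yl pivalate | C/C(=C\COc1cc(OC(=O)C(C)(C)C)c2ccc(=O)oc2c1)CCC=C(C)C | intermediate
5 | (2'E,6'E)-8'-oxo derivative of 4 (8'-enal) | C/C(=C\COc1cc(OC(=O)C(C)(C)C)c2ccc(=O)oc2c1)CC/C=C(\C)C=O | intermediate
6 | (2'E,6'E)-8'-hydroxy derivative of 4 | C/C(=C\COc1cc(OC(=O)C(C)(C)C)c2ccc(=O)oc2c1)CC/C=C(\C)CO | intermediate
7 | (2'E,6'E)-8'-bromo derivative of 4 | C/C(=C\COc1cc(OC(=O)C(C)(C)C)c2ccc(=O)oc2c1)CC/C=C(\C)CBr | intermediate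
8 | 2-methylbut-3-yn-2-ol | C#CC(C)(C)O | starting material
9 | (E)-2-methyl-4-(tributylstannyl)but-3-en-2-ol | CCCC[Sn](CCCC)(CCCC)/C=C/C(C)(C)O | intermediate
10 | (2'E,6'E,9'E)-11'-hydroxy triene ether, 5-pivalate | C/C(=C\COc1cc(OC(=O)C(C)(C)C)c2ccc(=O)oc2c1)CC/C=C(\C)C/C=C/C(C)(C)O | intermediate
11 | (9'S,10'R)-trans-9',10'-epoxy-11'-ol, 5-pivalate | C/C(=C\COc1cc(OC(=O)C(C)(C)C)c2ccc(=O)oc2c1)CC/C=C(\C)C[C@@H]3O[C@H]3C(C)(C)O | intermediate
12 | (9'R,10'R)-9'-benzoyloxy-10',11'-diol, 5-pivalate | C/C(=C\COc1cc(OC(=O)C(C)(C)C)c2ccc(=O)oc2c1)CC/C=C(\C)C[C@@H](OC(=O)c3ccccc3)[C@@H](O)C(C)(C)O | intermediate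
13 | 5-hydroxy-7-{[(2E,6E,9R,10R)-9,10,11-trihydroxy-3,7,11-trimethyldodeca-2,6-dien-1-yl]oxy}-2H-chromen-2-one | C/C(=C\COc1cc(O)c2ccc(=O)oc2c1)CC/C=C(\C)C[C@@H](O)[C@@H](O)C(C)(C)O | target

## Step count and least certain steps

Total step count: 8 (seven in the main line and one for stannane 9). Longest linear sequence: 7 steps (1 → 4 → 6 → 7 → 10 → 11 → 12 → 13).

**Step 6 (key step).**
- Risk: The most likely failure is insufficient facial discrimination. The carbinol carries two equal methyl groups and the far alkene substituent is a flexible chain, so the ligand pocket has little to grip. Slow turnover of the crowded tertiary alkoxide on the metal is the second risk.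
- Fallback: Catalytic enantioselection is replaced by separation of diastereomers, setting out from 10.
  - Directed epoxidation with VO(acac)2/tBuOOH in CH2Cl2 should be just as chemoselective. It gives the racemic trans-epoxide, that is 11 together with its mirror image, the (9'R,10'S)-epoxide F1.
  - Opening as in step 7, with enantiopure (S)-2-methoxy-2-phenylacetic acid in place of benzoic acid, turns the pair into two diastereomeric C9' esters: the (9'R,10'R) ester F2 and the (9'S,10'S) ester F3. These are separated by chromatography or crystallisation.
  - Methanolysis of F2 as in step 8 comes back to the route at 13.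

**Step 7.**
- Risk: Partial attack at C10' would lead after step 8 to the mirror-image triol and so erode the enantiopurity rather than the diastereomeric purity. Sluggish chelation of the tertiary alcohol could also call for forcing conditions, under which the allyl aryl ether starts to ionise.
- Fallback: The regiochemical logic is reversed, from intermolecular attack at C9' to intramolecular attack at C10', setting out from 10.
  - Step 6 is run with the mirror-image ligand to give the (9'R,10'S)-epoxide F1.
  - PhNCO with catalytic DBU converts the C11'–OH into the phenylcarbamate F4.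
  - BF3·OEt2 in Et2O at −20 °C lets the carbamate carbonyl oxygen attack C10' in the 5-exo mode with inversion. Aqueous acid then hydrolyses the iminocarbonate to the (9'R,10'R)-10',11'-cyclic carbonate F5, with C9'–OH retained.
  - K2CO3/MeOH removes the carbonate and the pivalate and comes back to the route at 13.

**Step 5.**
- Risk: There are three:
  - competing ionisation of the O7–C1' allyl aryl ether by zerovalent palladium;
  - loss of the E geometry at C6'=C7' through π–σ–π isomerisation of the allyl complex;
  - migration of the skipped diene into conjugation.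
- Fallback: Palladium is avoided, setting out from 7 and 8.
  - CuI, K2CO3 and NaI in DMF at rt couple the terminal alkyne with the allyl bromide at C8' to give the skipped enyne F6.
  - Trans-hydrosilylation with (EtO)3SiH and [Cp*Ru(MeCN)3]PF6 (cat.) in CH2Cl2 places silicon on C9', distal to the hydroxyl group, and gives the (Z)-vinylsilane F7.
  - Protodesilylation with TBAF/CuI proceeds with retention and comes back to the route at 10.

**Step 1.**
- Risk: Competing alkylation at O5, double alkylation, or C-alkylation of the electron-rich ring A would lower the throughput and complicate the separation.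
- Fallback: Reliance on relative acidity in the alkylation is replaced by a protecting-group differentiation, setting out from 1.
  - Exhaustive acylation (PivCl, Et3N, DMAP) gives the 5,7-bis(pivalate) F8.
  - Thiolysis with PhSH and catalytic imidazole in NMP should remove the less hindered 7-ester, which is the ester of the better leaving phenoxide, and give 7-hydroxy-2-oxo-2H-chromen-5-yl pivalate F9.
  - Alkylation of its only free phenol with 2 (K2CO3, acetone) comes back to the route at 4.

## Further compounds

F1 | step 6 | (9'R,10'S)-trans-9',10'-epoxy-11'-ol, 5-pivalate (mirror image of 11) | C/C(=C\COc1cc(OC(=O)C(C)(C)C)c2ccc(=O)oc2c1)CC/C=C(\C)C[C@H]3O[C@@H]3C(C)(C)O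
F2 | step 6 | (9'R,10'R)-9'-O-[(S)-2-methoxy-2-phenylacetyl]-10',11'-diol, 5-pivalate | C/C(=C\COc1cc(OC(=O)C(C)(C)C)c2ccc(=O)oc2c1)CC/C=C(\C)C[C@@H](OC(=O)[C@@H](OC)c3ccccc3)[C@@H](O)C(C)(C)O
F3 | step 6 | (9'S,10'S)-9'-O-[(S)-2-methoxy-2-phenylacetyl]-10',11'-diol, 5-pivalate | C/C(=C\COc1cc(OC(=O)C(C)(C)C)c2ccc(=O)oc2c1)CC/C=C(\C)C[C@H](OC(=O)[C@@H](OC)c3ccccc3)[C@H](O)C(C)(C)O
F4 | step 7 | (9'R,10'S)-trans-epoxide C11' N-phenylcarbamate, 5-pivalate | C/C(=C\COc1cc(OC(=O)C(C)(C)C)c2ccc(=O)oc2c1)CC/C=C(\C)C[C@H]3O[C@@H]3C(C)(C)OC(=O)Nc4ccccc4
F5 | step 7 | (9'R,10'R)-9'-hydroxy-10',11'-cyclic carbonate, 5-pivalate | C/C(=C\COc1cc(OC(=O)C(C)(C)C)c2ccc(=O)oc2c1)CC/C=C(\C)C[C@@H](O)[C@H]3OC(=O)OC3(C)C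
F6 | step 5 | (2'E,6'E)-11'-hydroxy-9'-yne ether, 5-pivalate (skipped enyne) | C/C(=C\COc1cc(OC(=O)C(C)(C)C)c2ccc(=O)oc2c1)CC/C=C(\C)CC#CC(C)(C)O
F7 | step 5 | (Z)-9'-(triethoxysilyl)-9'-ene-11'-ol, 5-pivalate | C/C(=C\COc1cc(OC(=O)C(C)(C)C)c2ccc(=O)oc2c1)CC/C=C(\C)C/C(=C/C(C)(C)O)[Si](OCC)(OCC)OCC
F8 | step 1 | 2-oxo-2H-chromene-5,7-diyl bis(pivalate) | CC(C)(C)C(=O)Oc1cc(OC(=O)C(C)(C)C)c2ccc(=O)oc2c1
F9 | step 1 | 7-hydroxy-2-oxo-2H-chromen-5-yl pivalate | Oc1cc(OC(=O)C(C)(C)C)c2ccc(=O)oc2c1
A1 | alternative 1 | (2E,6E,9R,10R)-9,10-O-isopropylidene-3,7,11-trimethyldodeca-2,6-diene-1,9,10,11-tetraol | C/C(=C\CO)CC/C=C(\C)C[C@H]1OC(C)(C)O[C@H]1C(C)(C)O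
A2 | alternative 2 | racemic 5-hydroxy-7-{[(2E,6E)-9-hydroxy-3,7,11-trimethyldodeca-2,6,10-trien-1-yl]oxy}coumarin | C/C(=C\COc1cc(O)c2ccc(=O)oc2c1)CC/C=C(\C)CC(O)C=C(C)C
A3 | alternative 2 | (9'R,10'R)-erythro-10',11'-epoxy-9'-ol ether of 5-hydroxycoumarin | C/C(=C\COc1cc(O)c2ccc(=O)oc2c1)CC/C=C(\C)C[C@@H](O)[C@H]3OC3(C)C
A4 | alternative 3 | 2-{(4R,5R)-5-[(E)-3-iodo-2-methylprop-2-en-1-yl]-2,2-dimethyl-1,3-dioxolan-4-yl}propan-2-ol | I/C=C(\C)C[C@H]1OC(C)(C)O[C@H]1C(C)(C)O
A5 | alternative 3 | (E)-6-[(5-hydroxy-2-oxo-2H-chromen-7-yl)oxy]-4-methylhex-4-enoic acid | C/C(=C\COc1cc(O)c2ccc(=O)oc2c1)CCC(=O)O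
A6 | alternative 3 | 2,3-O-isopropylidene-D-erythronolactone | CC1(C)O[C@@H]2COC(=O)[C@@H]2O1
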